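(All runs come from a simulation with constants of no real substance; the scatter is artificial.)

The ratio to watch in the autumn flask, in answer to your request for a quick number and your hunch that its catalyst has died, is the amount of product divided by substrate left times reagent left, each taken as a fraction of the substrate charge.

| flask | substrate | reagent | catalyst | temperature | remark | time |
|---|---|---|---|---|---|---|
| autumn | 20 mM | 0.95 equiv | 5 mol% | 40 °C | the very flask that is asked about, followed so far |  |
| dawn | 20 mM | 0.64 equiv | 5 mol% | 46 °C | run made earlier |  |
| flask | 20 mM | 0.950 equiv | 5 mol% | 40 °C |  | 30 h |

| run | time / h | product / % |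
|---|---|---|
| autumn | 4.00 | 52.6 |
| autumn | 8.00 | 64.5 |
| autumn | 12.0 | 67.8 |
| autumn | 15.0 | 69.1 |
| autumn | 20.0 | 69.7 |
| autumn | 25.0 | 69.2 |
| autumn | 30.0 | 71.0 |
| dawn | 0.250 | 7.0 |
| dawn | 0.667 | 16.2 |
| dawn | 1.33 | 26.2 |
| dawn | 2.00 | 32.7 |
| dawn | 2.50 | 36.5 |
| dawn | 3.00 | 39.8 |
| dawn | 4.00 | 43.8 |

(each reading ± 0.5 percentage points)

- eta: change nothing and wait 15 h more
- beta: at 30 h take out 90% of the product then present, then wait 15 h
- epsilon: at 30 h raise the temperature by 10 K, then wait 15 h
- alpha: at 30 h add reagent, 50.0% of the amount charged, then wait 15 h
- theta: at 30 h add catalyst, 50.0% of the amount charged, then wait 15 h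

- product, in percent of the substrate first charged, at 30 h
- which option adds most product ("none" when 2 percentage points or less is all one gets) (eta / beta / epsilon / alpha / theta / none)
- product present, with what was taken out counted in, in percent of the substrate first charged, after beta
- product present, with what was taken out counted in, in percent of the substrate first charged, after alpha

- removed product is counted in
- the numbers in the tables scatter by 0.5 percentage points (one standard deviation)
- additions bring no volume worth counting

From 15.0 h on, the autumn readings average 69.8%, each with a scatter of 0.5 percentage points. Taking one reagent per substrate, with 0.95 equiv charged, the ratio then reads 9.13, and this frozen value, the standing quotient, is what I carry, reading the stop as an equilibrium and assuming that heat and extra catalyst leave the quotient where it is.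

On that reading I commit to about 69.8% for now and expect nothing from waiting. With 50.0% more reagent, option alpha, the quotient is regained with product at 84.2%. After taking out 90% of the product, option beta, it is regained with product at 82.6%, removed product counted. Both figures are ceilings which 15 h may not reach, and I choose alpha because its ceiling stands higher.

The forecast gives 70% for now, alpha as best, 81.5% after beta, below my ceiling, and 84.2% after alpha. Against your hunch it argues that “A decay fit needs faster decay at 40 °C” than at the warmer temperature of the dawn run.

The flask gives 70.0% for now, alpha as best with a gain of 14 points against 12 points for beta, 81.6% after beta and 84.3% after alpha.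

    substrate + reagent + catalyst ⇌ catalyst + product (K = 470 M⁻¹, k = 4.83 M⁻² s⁻¹, Ea = 45.0 kJ mol⁻¹, ΔH = −1.00 kJ mol⁻¹)
    (constants at 40 °C)

In the autumn flask at 30.0 h the catalyst is still 100% able to turn over and the forward rate alone corresponds to a substrate half-life of 8.0 h, yet the backward rate stands at 99.7% of the forward rate, and waiting 15 h more adds 0.035 points. The quotient 9.13 gave 84.2% for alpha in the autumn flask, where 84.3% stands, and with 1.60 equiv of reagent on the same substrate charge it gives 87.0% for the neighbour flask, which reaches 87.2%.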